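All runs stem from a simulated flask from invented constants, noise included.

At 8.0 h, the time of reading, turn each percentage of D back into a concentration before you compare flasks.

| setting | amber | teal | Monday's | Thursday's | Tuesday's | Saturday's | Wednesday's |
|---|---|---|---|---|---|---|---|
| Z | 0.56 M | 1.4 M | 0.40 M | 0.50 M | 1.2 M | 0.25 M | 0.80 M |
| Q | 80 mM (held) | 80 mM (held) | 80 mM (held) | 80 mM (held) | 80 mM (held) | 80 mM (held) | 80 mM (held) |
| remark | run made earlier | run made earlier |  |  |  |  |  |
| time |  |  | 8.0 h | 8.0 h | 8.0 h | 8.0 h | 8.0 h |

| run | time / h | D / % | Z / % |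
|---|---|---|---|
| amber | 1.50 | 1.0 | 92.3 |
| amber | 3.00 | 4.4 | 83.8 |
| amber | 5.00 | 7.4 | 74.6 |
| amber | 6.00 | 9.7 | 69.2 |
| amber | 8.00 | 13.2 | 60.4 |
| teal | 0.667 | 0 | 96.7 |
| teal | 1.33 | 0.6 | 96.7 |
| teal | 2.50 | 0.7 | 95.9 |
| teal | 4.00 | 2.9 | 90.9 |
| teal | 8.00 | 5.6 | 83.1 |

(each reading ± 1 percentage point)

- the flasks put in order of amount of D, in percent of the Z charged, best first, at 8.0 h (Monday's / Thursday's / Tuesday's / Saturday's / Wednesday's)
- the amount of D, in percent of the Z charged of the flask you put first, at 8.0 h
- the amount of D, in percent of the Z charged of the flask you put last, at 8.0 h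

- as a solid, counted per litre of solution: Z
- at the start none of Z is in solution
- at the start none of Q is in solution
- what has only dissolved of Z counts as not reacted

The amber run then holds 0.0739 M of D and the teal run 0.0784 M, equal within the scatter, although teal was charged with 2.50 times as much Z. So the rate follows a concentration that the charge does not move, which points to dissolved Z standing at one level while solid remains, and the making of D is zero order in the charge. Call the mean of the two the D made per litre by this time, 0.0762 M, and divide it by a flask's charge to get its percentage. The rule assumes that solid lasts, and the two runs lose on average 0.229 M of solid Z, so Saturday's charge of 0.25 M should just outlast the time. You therefore rank the flasks from smallest charge to largest, with 30.5% for Saturday's and 6.35% for Tuesday's. The forecast gives the same order, Saturday's > Monday's > Thursday's > Wednesday's > Tuesday's, with a top of 23%, lower than yours, and a low of 6.2%, reasoning that “Once the solid is gone, the rate falls.” The flasks give Saturday's > Monday's > Thursday's > Wednesday's > Tuesday's, with 27.9% in Saturday's and 5.81% in Tuesday's.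

    Z ⇌ X, rate k1*(cs1 - [X]) while solid is left; crystals form when [X] > cs1 (solubility = 0.600 M, k = 0.0510 h⁻¹)
    X + L → D (k = 4.20 L mol⁻¹ h⁻¹)
    X + D → G (k = 1.20 L mol⁻¹ h⁻¹)
    Q ⇌ L, rate k4*(csat - [L]) (kL = 2.30 h⁻¹)
    D ⇌ E (K = 1.80, k = 0.160 h⁻¹)
    L ⇌ J (K = 24.0, k = 0.130 h⁻¹)

Saturday's and Tuesday's, with charges 4.80 times apart, hold 0.0697 M and 0.0697 M of D, with X, the dissolved Z, at 0.0733 M and 0.0733 M, while solid Z still stands at 11.2% and 81.5% of their charges. Now put 0.0762 M to use on a further flask, like Tuesday's but charged with 0.30 M: the division gives 25.4%, and that flask, with 26.0% of its Z still solid, holds 23.2% of D.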